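**Plan**

- Cuts, in retrosynthetic order: C7–OH and C8=O (diosphenol ← 6,7-epoxy ketone ← dienone ← 1,4-diene), C6–CH3 (enol triflate coupling), C1–C8a (ring A), C4–C4a (B-alkyl Suzuki–Miyaura), the side-chain C=C (Horner–Wadsworth–Emmons), C5–CH2 (Michael addition).
- Forward: ring B is the ring of 2-methylcyclohexane-1,3-dione; its C2 becomes C5 and its two carbonyl carbons become C4a and C6. The side chain is joined first, the ring A chain second, ring A is closed third, and ring B is oxidised last.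
- Feature used: C1 is a fully substituted carbon next to the C2 oxygen, i.e. the tertiary carbon of a 2-methyl-2,3-epoxy alcohol, and C8a is one end of the tetrasubstituted C4a=C8a alkene shared by rings A and B. A C8a(H)=C4a alkene can therefore attack C1 and restore the alkene by loss of H8a.
- Stereochemistry: C5 comes from a Corey–Bakshi–Shibata desymmetrising reduction of the prochiral dione (the carbinol is oxidised later). C1 comes from a Sharpless asymmetric epoxidation and is relayed with inversion in the ring closure. The two centres are set independently.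
- The C6 enol triflate is carried through the ring closure as an electron-poor spectator and is exchanged for CH3 afterwards.

Key step: step 15

Remark: bicyclic compounds carry the locants of the target (C1 bears CH2O and CH3, C5 bears CH3 and the side chain). The CIP label of C5 changes along the route only because substituent priorities change; its spatial arrangement does not. Piv = 2,2-dimethylpropanoyl, Tf = trifluoromethylsulfonyl (triflate = trifluoromethanesulfonate), TBDPS = tert-butyldiphenylsilyl, TES = triethylsilyl, 9-BBN = 9-borabicyclo[3.3.1]nonane. Compounds 1, 2, 11 and the named reagents are taken as commercial.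

Step 1
Reactants: 1 2-methylcyclohexane-1,3-dione; 2 but-3-en-2-one
Product: 3 2-methyl-2-(3-oxobutyl)cyclohexane-1,3-dione
Conditions: H2O, AcOH (cat.), hydroquinone (cat.), 75 °C
Reagents that add atoms: none
Why: Michael addition of the acidic 1,3-dione to the enone (the first half of a Robinson annulation, stopped before the aldol stage under weakly acidic conditions) should give the triketone with the future C5 as a still prochiral quaternary carbon.

Step 2
Reactants: 3 2-methyl-2-(3-oxobutyl)cyclohexane-1,3-dione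
Product: 4 ethyl (2E)-3-methyl-5-(1-methyl-2,6-dioxocyclohexyl)pent-2-enoate
Conditions: NaH, THF, 0 °C → rt
Reagents that add atoms: ethyl 2-(diethoxyphosphoryl)acetate CCOC(=O)CP(=O)(OCC)OCC
Why: Horner–Wadsworth–Emmons olefination should take place only at the unhindered methyl ketone, the two ring carbonyls being flanked by the quaternary carbon, and should favour the (E)-enoate (a minor Z isomer would be removed by chromatography); no stereocentre is formed.

Step 3
Reactants: 4 ethyl (2E)-3-methyl-5-(1-methyl-2,6-dioxocyclohexyl)pent-2-enoate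
Product: 5 ethyl (2E)-5-[(1R,2R)-2-hydroxy-1-methyl-6-oxocyclohexyl]-3-methylpent-2-enoate
Conditions: (S)-2-methyl-CBS-oxazaborolidine (cat.), catecholborane, toluene, −78 °C
Reagents that add atoms: none
Why: Corey–Bakshi–Shibata reduction differentiates the two enantiotopic ring carbonyls, since the (S)-catalyst should give the (R)-carbinol (quaternary carbon as the large group) and hydride should enter anti to the longer substituent on the quaternary carbon, so that only the carbonyl leading to the (1R,2R)-ketol is reduced and the configuration of the future C5 is fixed (the minor diastereomer is separable).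

Step 4
Reactants: 5 ethyl (2E)-5-[(1R,2R)-2-hydroxy-1-methyl-6-oxocyclohexyl]-3-methylpent-2-enoate
Product: 6 ethyl (2E)-3-methyl-5-[(1R,2R)-1-methyl-6-oxo-2-(PivO)cyclohexyl]pent-2-enoate
Conditions: pyridine, DMAP (cat.), CH2Cl2, 0 °C → rt
Reagents that add atoms: 2,2-dimethylpropanoyl chloride CC(C)(C)C(=O)Cl
Why: Acylation of the hindered secondary alcohol under nucleophilic catalysis protects the beta-hydroxy ketone against retro-aldol cleavage in the following enolisation and touches no stereocentre.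

Step 5
Reactants: 6 ethyl (2E)-3-methyl-5-[(1R,2R)-1-methyl-6-oxo-2-(PivO)cyclohexyl]pent-2-enoate
Product: 7 ethyl (2E)-3-methyl-5-[(1R,6R)-1-methyl-6-(PivO)-2-(TfO)cyclohex-2-en-1-yl]pent-2-enoate
Conditions: KHMDS (KN(SiMe3)2), THF, −78 °C; then PhNTf2
Reagents that add atoms: N-phenylbis(trifluoromethanesulfonimide) O=S(=O)(N(c1ccccc1)S(=O)(=O)C(F)(F)F)C(F)(F)F
Why: Kinetic deprotonation can occur only at the single alpha methylene of the ring ketone (the other alpha carbon is quaternary), and O-triflation of the potassium enolate should give the enol triflate that marks the future C4a.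

Step 6
Reactants: 7 ethyl (2E)-3-methyl-5-[(1R,6R)-1-methyl-6-(PivO)-2-(TfO)cyclohex-2-en-1-yl]pent-2-enoate
Product: 8 (5R,6R)-5-hydroxy-6-[(3E)-5-hydroxy-3-methylpent-3-en-1-yl]-6-methylcyclohex-1-en-1-yl triflate
Conditions: DIBAL-H (i-Bu2AlH, excess), CH2Cl2, −78 → 0 °C
Reagents that add atoms: none
Why: Diisobutylaluminium hydride should reduce the conjugated ester to the allylic alcohol by 1,2-reduction and cleave the pivalate in the same operation, while the enol triflate is inert to hydride.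

Step 7
Reactants: 8 (5R,6R)-5-hydroxy-6-[(3E)-5-hydroxy-3-methylpent-3-en-1-yl]-6-methylcyclohex-1-en-1-yl triflate
Product: 9 (5R,6R)-5-hydroxy-6-methyl-6-[(3E)-3-methyl-5-(TBDPSO)pent-3-en-1-yl]cyclohex-1-en-1-yl triflate
Conditions: imidazole, CH2Cl2, 0 °C
Reagents that add atoms: tert-butyl(chloro)diphenylsilane CC(C)(C)[Si](Cl)(c1ccccc1)c1ccccc1
Why: Silylation with the bulky silyl chloride should be selective for the unhindered primary allylic alcohol over the secondary alcohol next to the quaternary carbon.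

Step 8
Reactants: 9 (5R,6R)-5-hydroxy-6-methyl-6-[(3E)-3-methyl-5-(TBDPSO)pent-3-en-1-yl]cyclohex-1-en-1-yl triflate
Product: 10 (6S)-6-methyl-6-[(3E)-3-methyl-5-(TBDPSO)pent-3-en-1-yl]-5-oxocyclohex-1-en-1-yl triflate
Conditions: Dess–Martin periodinane, NaHCO3, CH2Cl2, rt
Reagents that add atoms: none
Why: Dess–Martin oxidation converts the secondary alcohol into the ketone that marks the future C6 and erases the auxiliary carbinol centre, which leaves C5 as the only stereocentre.

Step 9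
Reactants: 11 prop-2-enal
Product: 12 ethyl (2E)-2-methylpenta-2,4-dienoate
Conditions: CH2Cl2, 0 °C → rt
Reagents that add atoms: ethyl 2-(triphenyl-λ5-phosphanylidene)propanoate CCOC(=O)C(C)=P(c1ccccc1)(c1ccccc1)c1ccccc1
Why: Wittig olefination with a stabilised ylide should give the (E)-2-methyl dienoate selectively.

Step 10
Reactants: 12 ethyl (2E)-2-methylpenta-2,4-dienoate
Product: 13 (2E)-2-methylpenta-2,4-dien-1-ol
Conditions: DIBAL-H (i-Bu2AlH), CH2Cl2, −78 °C
Reagents that add atoms: none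
Why: 1,2-Reduction of the ester with diisobutylaluminium hydride should give the (E)-dienol without touching the diene.

Step 11
Reactants: 10 (6S)-6-methyl-6-[(3E)-3-methyl-5-(TBDPSO)pent-3-en-1-yl]-5-oxocyclohex-1-en-1-yl triflate; 13 (2E)-2-methylpenta-2,4-dien-1-ol
Product: 15 (2S)-3-[(3E)-5-hydroxy-4-methylpent-3-en-1-yl]-2-methyl-2-[(3E)-3-methyl-5-(TBDPSO)pent-3-en-1-yl]cyclohex-3-en-1-one, via bis(9-BBN) adduct 14 (not isolated)
Conditions: 13, 9-BBN-H (2.2 equiv), THF, 0 °C → rt; then 10, Pd(dppf)Cl2 (cat.), K3PO4 (aq), DMF, 50 °C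
Reagents that add atoms: none
Why: B-alkyl Suzuki–Miyaura coupling, in which 9-BBN-H first caps the hydroxyl group as a borinate and then hydroborates only the terminal vinyl group of the diene at its end carbon, so that the primary alkylborane should couple with the enol triflate under palladium catalysis to form the C4–C4a bond while the aqueous base hydrolyses the borinate.

Step 12
Reactants: 15 (2S)-3-[(3E)-5-hydroxy-4-methylpent-3-en-1-yl]-2-methyl-2-[(3E)-3-methyl-5-(TBDPSO)pent-3-en-1-yl]cyclohex-3-en-1-one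
Product: 16 (2S)-3-[2-[(2R,3R)-3-(hydroxymethyl)-3-methyloxiran-2-yl]ethyl]-2-methyl-2-[(3E)-3-methyl-5-(TBDPSO)pent-3-en-1-yl]cyclohex-3-en-1-one
Conditions: Ti(OiPr)4 (cat.), D-(−)-diethyl tartrate (cat.), 4 Å molecular sieves, CH2Cl2, −20 °C
Reagents that add atoms: tert-butyl hydroperoxide CC(C)(C)OO
Why: Sharpless asymmetric epoxidation is directed by the free allylic hydroxyl, so only the ring A chain alkene reacts, and D-(−)-diethyl tartrate should deliver oxygen to the face that gives the (2R,3R)-epoxide (reagent control), which carries the future C1 and C2.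

Step 13
Reactants: 16 (2S)-3-[2-[(2R,3R)-3-(hydroxymethyl)-3-methyloxiran-2-yl]ethyl]-2-methyl-2-[(3E)-3-methyl-5-(TBDPSO)pent-3-en-1-yl]cyclohex-3-en-1-one
Product: 17 (2S)-2-methyl-2-[(3E)-3-methyl-5-(TBDPSO)pent-3-en-1-yl]-3-[2-[(2R,3R)-3-methyl-3-(TESOCH2)oxiran-2-yl]ethyl]cyclohex-3-en-1-one
Conditions: imidazole, CH2Cl2, 0 °C
Reagents that add atoms: chlorotriethylsilane CC[Si](Cl)(CC)CC
Why: Silylation of the primary alcohol gives an ether that can neither chelate the Lewis acid nor attack C1 as a neighbouring group in the ring closure.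

Step 14
Reactants: 17 (2S)-2-methyl-2-[(3E)-3-methyl-5-(TBDPSO)pent-3-en-1-yl]-3-[2-[(2R,3R)-3-methyl-3-(TESOCH2)oxiran-2-yl]ethyl]cyclohex-3-en-1-one
Product: 18 (6S)-6-methyl-6-[(3E)-3-methyl-5-(TBDPSO)pent-3-en-1-yl]-5-[2-[(2R,3R)-3-methyl-3-(TESOCH2)oxiran-2-yl]ethyl]cyclohexa-1,4-dien-1-yl triflate
Conditions: KHMDS (KN(SiMe3)2), THF, −78 °C; then PhNTf2
Reagents that add atoms: N-phenylbis(trifluoromethanesulfonimide) O=S(=O)(N(c1ccccc1)S(=O)(=O)C(F)(F)F)C(F)(F)F
Why: Kinetic enolisation toward the only alpha methylene (C7) and O-triflation should give the C6 enol triflate, the epoxide and the silyl ethers being inert to the amide base at low temperature.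

Step 15
Reactants: 18 (6S)-6-methyl-6-[(3E)-3-methyl-5-(TBDPSO)pent-3-en-1-yl]-5-[2-[(2R,3R)-3-methyl-3-(TESOCH2)oxiran-2-yl]ethyl]cyclohexa-1,4-dien-1-yl triflate
Product: 20 (1S,2R,5S)-2-hydroxy-1-(hydroxymethyl)-1,5-dimethyl-5-[(3E)-3-methyl-5-(TBDPSO)pent-3-en-1-yl]-1,2,3,4,5,8-hexahydronaphthalen-6-yl triflate, via cyclized triethylsilyl ether 19 (not isolated)
Conditions: MeAlCl2 (2 equiv), CH2Cl2, −78 °C; then 1 M HCl, THF, rt
Reagents that add atoms: none
Why: MeAlCl2 activates the epoxide oxygen of 18, the C8a=C4a π bond attacks the tertiary carbon C1 anti to the departing oxygen, and the resulting tertiary C4a cation loses the C8a proton to give the tetrasubstituted C4a=C8a alkene, after which the acidic work-up removes the triethylsilyl group from 19. The closest known reaction type is the epoxide-initiated cation–olefin (polyene-type) cyclisation terminated by proton loss. Ring A closes in a 6-endo mode at both partners (endo opening of the epoxide at C1 and endo attack on the alkene at C8a) through a chair-like transition state. C1 is controlled by the (2R,3R)-epoxide, because anti opening inverts C1 and so relays the Sharpless-derived configuration to the quaternary carbon, while C2 keeps the epoxide configuration; C8a ends sp2, so the face of the ring B alkene that reacts does not matter and the remote C5 need not exert any control. The step needs regioselection for C1 over C2 (secured by the more substituted epoxide carbon and the six-membered transition state), proton loss toward C8a (the more substituted alkene position is expected to be favoured), and inertness of the other π systems: the side-chain alkene cannot reach C1, the electron-poor C6 enol triflate neither attacks nor stabilises a cation at C5 (which suppresses a methyl shift from C5 to C4a), and the silyl ether, unlike an ester, cannot attack C1.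

Step 16
Reactants: 20 (1S,2R,5S)-2-hydroxy-1-(hydroxymethyl)-1,5-dimethyl-5-[(3E)-3-methyl-5-(TBDPSO)pent-3-en-1-yl]-1,2,3,4,5,8-hexahydronaphthalen-6-yl triflate
Product: 21 [(1S,2R,5S)-2-hydroxy-1,5-dimethyl-5-[(3E)-3-methyl-5-(TBDPSO)pent-3-en-1-yl]-6-(TfO)-1,2,3,4,5,8-hexahydronaphthalen-1-yl]methyl acetate
Conditions: 2,4,6-collidine, CH2Cl2, −78 → −40 °C
Reagents that add atoms: acetyl chloride CC(=O)Cl
Why: Acetylation under kinetic control should take the primary alcohol in preference to the secondary C2 hydroxyl, which is flanked by the quaternary C1.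

Step 17
Reactants: 21 [(1S,2R,5S)-2-hydroxy-1,5-dimethyl-5-[(3E)-3-methyl-5-(TBDPSO)pent-3-en-1-yl]-6-(TfO)-1,2,3,4,5,8-hexahydronaphthalen-1-yl]methyl acetate
Product: 22 [(1S,2R,5R)-2-hydroxy-1,5,6-trimethyl-5-[(3E)-3-methyl-5-(TBDPSO)pent-3-en-1-yl]-1,2,3,4,5,8-hexahydronaphthalen-1-yl]methyl acetate
Conditions: Pd(PPh3)4 (cat.), THF, 50 °C
Reagents that add atoms: methylzinc chloride (MeZnCl, 3 equiv) C[Zn]Cl
Why: Negishi cross-coupling should replace the enol triflate by methyl with retention of the alkene position, the acetate and the silyl ether being inert to the organozinc reagent (one equivalent is consumed by the free hydroxyl).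

Step 18
Reactants: 22 [(1S,2R,5R)-2-hydroxy-1,5,6-trimethyl-5-[(3E)-3-methyl-5-(TBDPSO)pent-3-en-1-yl]-1,2,3,4,5,8-hexahydronaphthalen-1-yl]methyl acetate
Product: 23 [(1S,5R)-1,5,6-trimethyl-5-[(3E)-3-methyl-5-(TBDPSO)pent-3-en-1-yl]-2,8-dioxo-1,2,3,4,5,8-hexahydronaphthalen-1-yl]methyl acetate
Conditions: PDC ((C5H5NH)2Cr2O7, excess), Celite, benzene, rt
Reagents that add atoms: tert-butyl hydroperoxide CC(C)(C)OO
Why: Chromium-mediated allylic oxidation with tert-butyl hydroperoxide should attack the doubly allylic C8 methylene, the weakest C–H bond of the molecule, to give the cross-conjugated dienone, and the hexavalent chromium reagent oxidises the C2 carbinol to the ketone in the same flask, which erases the C2 centre.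

Step 19
Reactants: 23 [(1S,5R)-1,5,6-trimethyl-5-[(3E)-3-methyl-5-(TBDPSO)pent-3-en-1-yl]-2,8-dioxo-1,2,3,4,5,8-hexahydronaphthalen-1-yl]methyl acetate
Product: 24 [(1S,5S)-6,7-epoxy-1,5,6-trimethyl-5-[(3E)-3-methyl-5-(TBDPSO)pent-3-en-1-yl]-2,8-dioxo-1,2,3,4,5,6,7,8-octahydronaphthalen-1-yl]methyl acetate (C6/C7 configuration not controlled)
Conditions: DBU, CH2Cl2, 0 °C → rt
Reagents that add atoms: tert-butyl hydroperoxide CC(C)(C)OO
Why: Weitz–Scheffer (nucleophilic) epoxidation should take only the C6=C7 enone double bond, which carries an alpha hydrogen, and neither the tetrasubstituted C4a=C8a enone nor the isolated side-chain alkene; the epoxide configuration is irrelevant because both carbons become sp2 in the next step.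

Step 20
Reactants: 24 [(1S,5S)-6,7-epoxy-1,5,6-trimethyl-5-[(3E)-3-methyl-5-(TBDPSO)pent-3-en-1-yl]-2,8-dioxo-1,2,3,4,5,6,7,8-octahydronaphthalen-1-yl]methyl acetate
Product: 25 [(1S,5S)-7-hydroxy-1,5,6-trimethyl-5-[(3E)-3-methyl-5-(TBDPSO)pent-3-en-1-yl]-2,8-dioxo-1,2,3,4,5,8-hexahydronaphthalen-1-yl]methyl acetate
Conditions: p-TsOH·H2O (cat.), CH2Cl2, rt
Reagents that add atoms: none
Why: Acid-catalysed isomerisation of the alpha,beta-epoxy ketone (ring opening at the tertiary C6, then loss of the C7 proton) should give the enol of the 1,2-dione, which is the diosphenol.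

Step 21
Reactants: 25 [(1S,5S)-7-hydroxy-1,5,6-trimethyl-5-[(3E)-3-methyl-5-(TBDPSO)pent-3-en-1-yl]-2,8-dioxo-1,2,3,4,5,8-hexahydronaphthalen-1-yl]methyl acetate
Product: 26 [(1S,5S)-7-hydroxy-5-[(3E)-5-hydroxy-3-methylpent-3-en-1-yl]-1,5,6-trimethyl-2,8-dioxo-1,2,3,4,5,8-hexahydronaphthalen-1-yl]methyl acetate
Conditions: HF·pyridine, pyridine, THF, 0 °C → rt
Reagents that add atoms: none
Why: Fluoride-mediated cleavage of the silyl ether should free the allylic alcohol without affecting the acetate, the diosphenol or the dienone.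

**Compound list**

1 | 2-methylcyclohexane-1,3-dione | CC1C(=O)CCCC1=O | starting material
2 | but-3-en-2-one | CC(=O)C=C | starting material
3 | 2-methyl-2-(3-oxobutyl)cyclohexane-1,3-dione | CC(=O)CCC1(C)C(=O)CCCC1=O | intermediate
4 | ethyl (2E)-3-methyl-5-(1-methyl-2,6-dioxocyclohexyl)pent-2-enoate | CCOC(=O)/C=C(C)/CCC1(C)C(=O)CCCC1=O | intermediate
5 | ethyl (2E)-5-[(1R,2R)-2-hydroxy-1-methyl-6-oxocyclohexyl]-3-methylpent-2-enoate | O=C1CCC[C@@H](O)[C@@]1(C)CC/C(C)=C/C(=O)OCC | intermediate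
6 | ethyl (2E)-3-methyl-5-[(1R,2R)-1-methyl-6-oxo-2-(PivO)cyclohexyl]pent-2-enoate | O=C1CCC[C@@H](OC(=O)C(C)(C)C)[C@@]1(C)CC/C(C)=C/C(=O)OCC | intermediate
7 | ethyl (2E)-3-methyl-5-[(1R,6R)-1-methyl-6-(PivO)-2-(TfO)cyclohex-2-en-1-yl]pent-2-enoate | O=S(=O)(OC1=CCC[C@@H](OC(=O)C(C)(C)C)[C@@]1(C)CC/C(C)=C/C(=O)OCC)C(F)(F)F | intermediate
8 | (5R,6R)-5-hydroxy-6-[(3E)-5-hydroxy-3-methylpent-3-en-1-yl]-6-methylcyclohex-1-en-1-yl triflate | O=S(=O)(OC1=CCC[C@@H](O)[C@@]1(C)CC/C(C)=C/CO)C(F)(F)F | intermediate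
9 | (5R,6R)-5-hydroxy-6-methyl-6-[(3E)-3-methyl-5-(TBDPSO)pent-3-en-1-yl]cyclohex-1-en-1-yl triflate | O=S(=O)(OC1=CCC[C@@H](O)[C@@]1(C)CC/C(C)=C/CO[Si](c2ccccc2)(c3ccccc3)C(C)(C)C)C(F)(F)F | intermediate
10 | (6S)-6-methyl-6-[(3E)-3-methyl-5-(TBDPSO)pent-3-en-1-yl]-5-oxocyclohex-1-en-1-yl triflate | O=S(=O)(OC1=CCCC(=O)[C@@]1(C)CC/C(C)=C/CO[Si](c2ccccc2)(c3ccccc3)C(C)(C)C)C(F)(F)F | intermediate
11 | prop-2-enal | C=CC=O | starting material
12 | ethyl (2E)-2-methylpenta-2,4-dienoate | CCOC(=O)/C(C)=C/C=C | intermediate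
13 | (2E)-2-methylpenta-2,4-dien-1-ol | OC/C(C)=C/C=C | intermediate
14 | 9-[(2E)-5-(9-borabicyclo[3.3.1]nonan-9-yl)-2-methylpent-2-enoxy]-9-borabicyclo[3.3.1]nonane (not isolated) | C(/C(C)=C/CCB1C2CCCC1CCC2)OB1C2CCCC1CCC2 | intermediate
15 | (2S)-3-[(3E)-5-hydroxy-4-methylpent-3-en-1-yl]-2-methyl-2-[(3E)-3-methyl-5-(TBDPSO)pent-3-en-1-yl]cyclohex-3-en-1-one | OC/C(C)=C/CCC1=CCCC(=O)[C@@]1(C)CC/C(C)=C/CO[Si](c2ccccc2)(c3ccccc3)C(C)(C)C | intermediate
16 | (2S)-3-[2-[(2R,3R)-3-(hydroxymethyl)-3-methyloxiran-2-yl]ethyl]-2-methyl-2-[(3E)-3-methyl-5-(TBDPSO)pent-3-en-1-yl]cyclohex-3-en-1-one | OC[C@@]1(C)O[C@@H]1CCC2=CCCC(=O)[C@@]2(C)CC/C(C)=C/CO[Si](c3ccccc3)(c4ccccc4)C(C)(C)C | intermediate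
17 | (2S)-2-methyl-2-[(3E)-3-methyl-5-(TBDPSO)pent-3-en-1-yl]-3-[2-[(2R,3R)-3-methyl-3-(TESOCH2)oxiran-2-yl]ethyl]cyclohex-3-en-1-one | CC[Si](CC)(CC)OC[C@@]1(C)O[C@@H]1CCC2=CCCC(=O)[C@@]2(C)CC/C(C)=C/CO[Si](c3ccccc3)(c4ccccc4)C(C)(C)C | intermediate
18 | (6S)-6-methyl-6-[(3E)-3-methyl-5-(TBDPSO)pent-3-en-1-yl]-5-[2-[(2R,3R)-3-methyl-3-(TESOCH2)oxiran-2-yl]ethyl]cyclohexa-1,4-dien-1-yl triflate | CC[Si](CC)(CC)OC[C@@]1(C)O[C@@H]1CCC2=CCC=C(OS(=O)(=O)C(F)(F)F)[C@@]2(C)CC/C(C)=C/CO[Si](c3ccccc3)(c4ccccc4)C(C)(C)C | intermediate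
19 | (1S,2R,5S)-2-hydroxy-1,5-dimethyl-5-[(3E)-3-methyl-5-(TBDPSO)pent-3-en-1-yl]-1-(TESOCH2)-1,2,3,4,5,8-hexahydronaphthalen-6-yl triflate (not isolated) | CC[Si](CC)(CC)OC[C@@]1(C)[C@H](O)CCC2=C1CC=C(OS(=O)(=O)C(F)(F)F)[C@@]2(C)CC/C(C)=C/CO[Si](c3ccccc3)(c4ccccc4)C(C)(C)C | intermediate
20 | (1S,2R,5S)-2-hydroxy-1-(hydroxymethyl)-1,5-dimethyl-5-[(3E)-3-methyl-5-(TBDPSO)pent-3-en-1-yl]-1,2,3,4,5,8-hexahydronaphthalen-6-yl triflate | OC[C@@]1(C)[C@H](O)CCC2=C1CC=C(OS(=O)(=O)C(F)(F)F)[C@@]2(C)CC/C(C)=C/CO[Si](c3ccccc3)(c4ccccc4)C(C)(C)C | intermediate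
21 | [(1S,2R,5S)-2-hydroxy-1,5-dimethyl-5-[(3E)-3-methyl-5-(TBDPSO)pent-3-en-1-yl]-6-(TfO)-1,2,3,4,5,8-hexahydronaphthalen-1-yl]methyl acetate | CC(=O)OC[C@@]1(C)[C@H](O)CCC2=C1CC=C(OS(=O)(=O)C(F)(F)F)[C@@]2(C)CC/C(C)=C/CO[Si](c3ccccc3)(c4ccccc4)C(C)(C)C | intermediate
22 | [(1S,2R,5R)-2-hydroxy-1,5,6-trimethyl-5-[(3E)-3-methyl-5-(TBDPSO)pent-3-en-1-yl]-1,2,3,4,5,8-hexahydronaphthalen-1-yl]methyl acetate | CC(=O)OC[C@@]1(C)[C@H](O)CCC2=C1CC=C(C)[C@@]2(C)CC/C(C)=C/CO[Si](c3ccccc3)(c4ccccc4)C(C)(C)C | intermediate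
23 | [(1S,5R)-1,5,6-trimethyl-5-[(3E)-3-methyl-5-(TBDPSO)pent-3-en-1-yl]-2,8-dioxo-1,2,3,4,5,8-hexahydronaphthalen-1-yl]methyl acetate | CC(=O)OC[C@@]1(C)C(=O)CCC2=C1C(=O)C=C(C)[C@@]2(C)CC/C(C)=C/CO[Si](c3ccccc3)(c4ccccc4)C(C)(C)C | intermediate
24 | [(1S,5S)-6,7-epoxy-1,5,6-trimethyl-5-[(3E)-3-methyl-5-(TBDPSO)pent-3-en-1-yl]-2,8-dioxo-1,2,3,4,5,6,7,8-octahydronaphthalen-1-yl]methyl acetate (C6/C7 configuration not controlled) | CC(=O)OC[C@@]1(C)C(=O)CCC2=C1C(=O)C3OC3(C)[C@@]2(C)CC/C(C)=C/CO[Si](c4ccccc4)(c5ccccc5)C(C)(C)C | intermediate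
25 | [(1S,5S)-7-hydroxy-1,5,6-trimethyl-5-[(3E)-3-methyl-5-(TBDPSO)pent-3-en-1-yl]-2,8-dioxo-1,2,3,4,5,8-hexahydronaphthalen-1-yl]methyl acetate | CC(=O)OC[C@@]1(C)C(=O)CCC2=C1C(=O)C(O)=C(C)[C@@]2(C)CC/C(C)=C/CO[Si](c3ccccc3)(c4ccccc4)C(C)(C)C | intermediate
26 | [(1S,5S)-7-hydroxy-5-[(3E)-5-hydroxy-3-methylpent-3-en-1-yl]-1,5,6-trimethyl-2,8-dioxo-1,2,3,4,5,8-hexahydronaphthalen-1-yl]methyl acetate | CC(=O)OC[C@@]1(C)C(=O)CCC2=C1C(=O)C(O)=C(C)[C@@]2(C)CC/C(C)=C/CO | target

**Step count and risks**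

Total step count: 21 (steps 9 and 10 make the ring A chain). Longest linear sequence: 19 steps (steps 1–8 and 11–21).

Steps most likely to fail:

1. Step 15. The C4a cation may lose the C4 proton instead of the C8a proton (ene-type termination), which would place the double bond at C4=C4a. Fallback, setting out from 18 and returning at 23: the alkene position is then fixed by conjugation instead of by the proton loss. The ring closure under the conditions of step 15 would give the 4(4a)-ene triethylsilyl ether F1 and, after the acidic work-up, the 4(4a)-ene diol F2. Acetylation and Negishi methylation as in steps 16 and 17 would give the 4(4a)-ene acetate F3 and the 4(4a)-ene methylated diene F4. Chromium-mediated allylic oxidation (PDC, t-BuOOH) at C8, now allylic to C6=C7 only, together with oxidation of the C2 carbinol, should give the beta,gamma-unsaturated diketone F5. Its C8a hydrogen is both alpha to the C8 carbonyl and allylic, so DBU should move the C4=C4a double bond into conjugation and give 23.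

2. Step 19. Conjugate addition of the peroxide anion at C6, which bears a methyl group and lies next to the quaternary C5, may be too slow, or the epoxy ketone may rearrange along other paths in step 20. Fallback, setting out from 23 and returning at 25: radical hydration of the enone replaces the epoxidation. Mukaiyama-type conditions (Mn(dpm)3, i.e. tris(2,2,6,6-tetramethylheptane-3,5-dionato)manganese, cat., PhSiH3, O2, i-PrOH, then P(OEt)3) should add hydrogen at C6 and oxygen at C7 of the less substituted enone to give the alpha-hydroxy ketone F6. Dess–Martin oxidation to the 1,2-dione, which enolises toward C6, should then give 25.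

3. Step 2. The basic phosphonate anion may trigger intramolecular aldol addition of the side-chain methyl ketone to a ring carbonyl before olefination occurs. Fallback, setting out from 3 and returning at 6: the methyl ketone is masked before the ring is desymmetrised. Ketal exchange with 2-ethyl-2-methyl-1,3-dioxolane (p-TsOH cat.) should give the dioxolane dione F7. Corey–Bakshi–Shibata reduction as in step 3 should give the dioxolane ketol F8, and pivaloylation as in step 4 the dioxolane pivalate F9. Mild acid (PPTS, wet acetone) should free the keto pivalate F10, whose methyl ketone faces only one hindered ring ketone in the Horner–Wadsworth–Emmons reaction that gives 6.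

Further compounds
F1 | step 15 | (1S,2R,5S)-2-hydroxy-1,5-dimethyl-5-[(3E)-3-methyl-5-(TBDPSO)pent-3-en-1-yl]-1-(TESOCH2)-1,2,3,5,8,8a-hexahydronaphthalen-6-yl triflate (C8a configuration not controlled) | CC[Si](CC)(CC)OC[C@@]1(C)[C@H](O)CC=C2C1CC=C(OS(=O)(=O)C(F)(F)F)[C@@]2(C)CC/C(C)=C/CO[Si](c3ccccc3)(c4ccccc4)C(C)(C)C
F2 | step 15 | (1S,2R,5S)-2-hydroxy-1-(hydroxymethyl)-1,5-dimethyl-5-[(3E)-3-methyl-5-(TBDPSO)pent-3-en-1-yl]-1,2,3,5,8,8a-hexahydronaphthalen-6-yl triflate | OC[C@@]1(C)[C@H](O)CC=C2C1CC=C(OS(=O)(=O)C(F)(F)F)[C@@]2(C)CC/C(C)=C/CO[Si](c3ccccc3)(c4ccccc4)C(C)(C)C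
F3 | step 15 | [(1S,2R,5S)-2-hydroxy-1,5-dimethyl-5-[(3E)-3-methyl-5-(TBDPSO)pent-3-en-1-yl]-6-(TfO)-1,2,3,5,8,8a-hexahydronaphthalen-1-yl]methyl acetate | CC(=O)OC[C@@]1(C)[C@H](O)CC=C2C1CC=C(OS(=O)(=O)C(F)(F)F)[C@@]2(C)CC/C(C)=C/CO[Si](c3ccccc3)(c4ccccc4)C(C)(C)C
F4 | step 15 | [(1S,2R,5R)-2-hydroxy-1,5,6-trimethyl-5-[(3E)-3-methyl-5-(TBDPSO)pent-3-en-1-yl]-1,2,3,5,8,8a-hexahydronaphthalen-1-yl]methyl acetate | CC(=O)OC[C@@]1(C)[C@H](O)CC=C2C1CC=C(C)[C@@]2(C)CC/C(C)=C/CO[Si](c3ccccc3)(c4ccccc4)C(C)(C)C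
F5 | step 15 | [(1S,5R)-1,5,6-trimethyl-5-[(3E)-3-methyl-5-(TBDPSO)pent-3-en-1-yl]-2,8-dioxo-1,2,3,5,8,8a-hexahydronaphthalen-1-yl]methyl acetate | CC(=O)OC[C@@]1(C)C(=O)CC=C2C1C(=O)C=C(C)[C@@]2(C)CC/C(C)=C/CO[Si](c3ccccc3)(c4ccccc4)C(C)(C)C
F6 | step 19 | [(1S,5R)-7-hydroxy-1,5,6-trimethyl-5-[(3E)-3-methyl-5-(TBDPSO)pent-3-en-1-yl]-2,8-dioxo-1,2,3,4,5,6,7,8-octahydronaphthalen-1-yl]methyl acetate (C6/C7 configuration not controlled) | CC(=O)OC[C@@]1(C)C(=O)CCC2=C1C(=O)C(O)C(C)[C@@]2(C)CC/C(C)=C/CO[Si](c3ccccc3)(c4ccccc4)C(C)(C)C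
F7 | step 2 | 2-methyl-2-[2-(2-methyl-1,3-dioxolan-2-yl)ethyl]cyclohexane-1,3-dione | CC1(CCC2(C)C(=O)CCCC2=O)OCCO1
F8 | step 2 | (2R,3R)-3-hydroxy-2-methyl-2-[2-(2-methyl-1,3-dioxolan-2-yl)ethyl]cyclohexan-1-one | O=C1CCC[C@@H](O)[C@@]1(C)CCC2(C)OCCO2
F9 | step 2 | (1R,2R)-2-methyl-2-[2-(2-methyl-1,3-dioxolan-2-yl)ethyl]-3-oxocyclohexyl 2,2-dimethylpropanoate | O=C1CCC[C@@H](OC(=O)C(C)(C)C)[C@@]1(C)CCC2(C)OCCO2
F10 | step 2 | (1R,2R)-2-methyl-3-oxo-2-(3-oxobutyl)cyclohexyl 2,2-dimethylpropanoate | O=C1CCC[C@@H](OC(=O)C(C)(C)C)[C@@]1(C)CCC(C)=O
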